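Ring numbering used: C1 (stereocentre, carries the (E)-6-methylhepta-2,5-dien-2-yl chain), C2, C3=C4(Me) (Z), C5, C6, C7=C8(CO2H), C9, C10, C11=C12(Me) (E), C13, C14; this 14-membered carbocycle is the only ring.
Cuts, in retrosynthetic order: C8–C9 (opens the ring), the ester C–O bonds, C7=C8 (Wittig), C10–C11 (Negishi coupling), the two methyl–alkene bonds and the side-chain CH–CH2 bond (carboalumination and allylation of two alkynes), C1–C2 (enolate alkylation).
Enabling feature: C9 is a CH2 two carbons away from the C11=C12 alkene, so it is the carbon left when a 4-enoic acid loses CO2, and C8 is the alpha carbon of the C7=C8 enoate, so it can be carried as an alkenyl iodide; a C9 radical and a C8–nickel bond in one chain can close the ring.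
Forward: a nerol-derived (Z)-allylic bromide (C2–C7) alkylates a silyl-alkyne acyl oxazolidinone (C1, C11–C14); the acyl carbon becomes an alkyne and then the side chain; the second alkyne becomes the (E)-C11 iodide and is extended by C10, C9 and a carboxyl carbon; C7 becomes the (Z)-iodoenoate; the acid is activated and the chain is closed electrochemically between C8 and C9; the tert-butyl ester is removed last.
Stereochemistry: C1 (R) from the (S)-benzyloxazolidinone alkylation; C3=C4 (Z) from neryl acetate; C11=C12 and the side-chain alkene (E) from syn-carboalumination; C7=C8 from the (Z)-selective iodo-Wittig, kept with retention in the ring closure.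
Key step: step 19

Step 1
Reactants: 1 neryl acetate
Product: 3 (2Z)-6-hydroxy-3-methylhex-2-en-1-yl acetate, via ozonide 2 (not isolated)
Conditions: O3 (1.0 equiv), CH2Cl2, −78 °C; then NaBH4 (excess), MeOH, −78 → 0 °C
Reagents that add atoms: ozone ([O-][O+]=O)
Why: Ozonolysis with reductive work-up should cleave only the electron-rich 6,7-alkene, because the 2,3-alkene is deactivated by the allylic acetate, and the Z alkene is not touched.

Step 2
Reactants: 3 (2Z)-6-hydroxy-3-methylhex-2-en-1-yl acetate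
Product: 4 (2Z)-6-[(tert-butyldimethylsilyl)oxy]-3-methylhex-2-en-1-yl acetate
Conditions: t-BuMe2SiCl, imidazole, CH2Cl2, 0 °C → rt
Reagents that add atoms: tert-butyldimethylsilyl chloride (CC(C)(C)[Si](C)(C)Cl)
Why: Silylation of the primary alcohol protects the future C7 oxygen through the enolate, hydride and organoaluminium steps.

Step 3
Reactants: 4 (2Z)-6-[(tert-butyldimethylsilyl)oxy]-3-methylhex-2-en-1-yl acetate
Product: 5 (2Z)-6-[(tert-butyldimethylsilyl)oxy]-3-methylhex-2-en-1-ol
Conditions: K2CO3 (cat.), MeOH, 0 °C → rt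
Reagents that add atoms: none
Why: Methanolysis (transesterification) frees the allylic alcohol while the silyl ether is stable to mild base.

Step 4
Reactants: 5 (2Z)-6-[(tert-butyldimethylsilyl)oxy]-3-methylhex-2-en-1-ol
Product: 6 {[(4Z)-6-bromo-4-methylhex-4-en-1-yl]oxy}(tert-butyl)dimethylsilane
Conditions: CBr4, PPh3, CH2Cl2, −20 → 0 °C
Reagents that add atoms: carbon tetrabromide (BrC(Br)(Br)Br)
Why: Appel bromination converts the primary allylic alcohol to the bromide by SN2 displacement at low temperature, which should keep the Z alkene and avoid allylic transposition.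

Step 5
Reactants: 7 hex-5-ynoic acid
Product: 9 6-(triisopropylsilyl)hex-5-ynoic acid, via silyl ester 8 (not isolated)
Conditions: LiN(i-Pr)2 (2.2 equiv), THF, −78 → 0 °C; i-Pr3SiCl (2.2 equiv), −78 °C → rt; then 1 M HCl, THF, rt
Reagents that add atoms: chlorotriisopropylsilane (CC(C)[Si](Cl)(C(C)C)C(C)C)
Why: The carboxylate–acetylide dianion is silylated on oxygen and carbon and the labile silyl ester is hydrolysed on acidic work-up, which leaves a bulky C-silyl alkyne that masks this alkyne against the first carbometalation.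

Step 6
Reactants: 9 6-(triisopropylsilyl)hex-5-ynoic acid; 10 (4S)-4-benzyl-1,3-oxazolidin-2-one
Product: 12 (4S)-4-benzyl-3-[6-(triisopropylsilyl)hex-5-ynoyl]-1,3-oxazolidin-2-one, via mixed anhydride 11 (not isolated)
Conditions: t-BuCOCl, Et3N, THF, −20 °C; then LiCl, 10, −20 °C → rt
Reagents that add atoms: none
Why: N-acylation of the oxazolidinone through the mixed pivalic anhydride is the standard way to attach the Evans auxiliary.

Step 7
Reactants: 12 (4S)-4-benzyl-3-[6-(triisopropylsilyl)hex-5-ynoyl]-1,3-oxazolidin-2-one; 6 {[(4Z)-6-bromo-4-methylhex-4-en-1-yl]oxy}(tert-butyl)dimethylsilane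
Product: 14 (4S)-4-benzyl-3-[(2R)-2-{(2Z)-6-[(tert-butyldimethylsilyl)oxy]-3-methylhex-2-en-1-yl}-6-(triisopropylsilyl)hex-5-ynoyl]-1,3-oxazolidin-2-one, via sodium enolate 13 (not isolated)
Conditions: NaN(SiMe3)2, THF, −78 °C; then 6, −78 → −40 °C
Reagents that add atoms: none
Why: Evans alkylation, in which the chelated (Z)-sodium enolate is attacked by the allylic bromide on the face opposite the benzyl group of the (S)-auxiliary, should set C1 as R.

Step 8
Reactants: 14 the alkylated imide
Product: 15 (2R)-2-{(2Z)-6-[(tert-butyldimethylsilyl)oxy]-3-methylhex-2-en-1-yl}-6-(triisopropylsilyl)hex-5-yn-1-ol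
Conditions: LiBH4, MeOH (1 equiv), Et2O, 0 °C
Reagents that add atoms: none
Why: Reductive cleavage of the imide with lithium borohydride gives the primary alcohol without touching the stereocentre and returns the auxiliary.

Step 9
Reactants: 15 the primary alcohol
Product: 16 (2R)-2-{(2Z)-6-[(tert-butyldimethylsilyl)oxy]-3-methylhex-2-en-1-yl}-6-(triisopropylsilyl)hex-5-ynal
Conditions: Dess–Martin periodinane, CH2Cl2, 0 °C → rt
Reagents that add atoms: none
Why: Dess–Martin oxidation gives the alpha-branched aldehyde under near-neutral conditions that should not epimerise C1.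

Step 10
Reactants: 16 the aldehyde
Product: 17 (3R)-3-{(2Z)-6-[(tert-butyldimethylsilyl)oxy]-3-methylhex-2-en-1-yl}-7-(triisopropylsilyl)hepta-1,6-diyne
Conditions: dimethyl (1-diazo-2-oxopropyl)phosphonate, K2CO3, MeOH, 0 °C → rt
Reagents that add atoms: dimethyl (1-diazo-2-oxopropyl)phosphonate (COP(=O)(OC)C(=[N+]=[N-])C(C)=O)
Why: Ohira–Bestmann homologation turns the aldehyde into the terminal alkyne at C1 under mild base, to which the triisopropylsilyl alkyne and the silyl ether are stable.

Step 11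
Reactants: 17 the diyne; 18 prenyl chloride
Product: 20 tert-butyldimethyl{[(4Z,7R,8E)-4,8,12-trimethyl-7-[4-(triisopropylsilyl)but-3-yn-1-yl]trideca-4,8,11-trien-1-yl]oxy}silane, via alkenylalane 19 (not isolated)
Conditions: Me3Al (2.5 equiv), Cp2ZrCl2 (0.25 equiv), CH2Cl2, 0 °C → rt; then 18, Pd(PPh3)4 (5 mol %), THF, rt
Reagents that add atoms: trimethylaluminium (C[Al](C)C)
Why: Zirconium-catalysed syn-carboalumination (Negishi) of the free terminal alkyne puts methyl on the internal carbon and aluminium cis to it, and palladium-catalysed allylation of the alkenylalane at the unsubstituted terminus of prenyl chloride should give the (E)-1,4-diene side chain while the silyl alkyne stays inert.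

Step 12
Reactants: 20 the silyl-protected trienyne
Product: 21 (4Z,7R,8E)-7-(but-3-yn-1-yl)-4,8,12-trimethyltrideca-4,8,11-trien-1-ol
Conditions: Bu4NF, THF, 0 °C → rt
Reagents that add atoms: none
Why: Fluoride desilylation removes the O-silyl and the C-silyl group in one operation and unmasks the C7 hydroxyl and the second terminal alkyne.

Step 13
Reactants: 21 the alkynol
Product: 23 (4Z,7R,8E)-7-[(3E)-4-iodo-3-methylbut-3-en-1-yl]-4,8,12-trimethyltrideca-4,8,11-trien-1-ol, via alkenylalane 22 (not isolated)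
Conditions: Me3Al (3.5 equiv), Cp2ZrCl2 (0.3 equiv), CH2Cl2, 0 °C → rt; then I2, THF, −30 °C
Reagents that add atoms: trimethylaluminium (C[Al](C)C); iodine ([I][I])
Why: The same syn-carboalumination followed by iodinolysis with retention should give the (E)-alkenyl iodide that fixes the C11=C12 geometry, the hydroxyl being carried as its aluminium alkoxide.

Step 14
Reactants: 23 the alkenyl iodide; 24 (3-ethoxy-3-oxopropyl)zinc bromide
Product: 25 ethyl (4E,8R,10Z)-14-hydroxy-5,11-dimethyl-8-[(2E)-6-methylhepta-2,5-dien-2-yl]tetradeca-4,10-dienoate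
Conditions: 24 (3 equiv), Pd(PPh3)4 (5 mol %), THF/DMA, rt → 40 °C
Reagents that add atoms: none
Why: Negishi sp2–sp3 coupling of the alkenyl iodide with the zinc homoenolate proceeds with retention of alkene geometry and brings in C10, C9 and the ester carbon, the excess zinc reagent tolerating the free alcohol.

Step 15
Reactants: 25 the hydroxy ester
Product: 26 ethyl (4E,8R,10Z)-5,11-dimethyl-8-[(2E)-6-methylhepta-2,5-dien-2-yl]-14-oxotetradeca-4,10-dienoate
Conditions: Dess–Martin periodinane, CH2Cl2, 0 °C → rt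
Reagents that add atoms: none
Why: Dess–Martin oxidation gives the C7 aldehyde without affecting the ester or the alkenes.

Step 16
Reactants: 26 the aldehyde ester; 27 tert-butyl (triphenyl-λ5-phosphanylidene)acetate
Product: 28 1-tert-butyl 16-ethyl (2Z,6Z,9R,12E)-2-iodo-6,12-dimethyl-9-[(2E)-6-methylhepta-2,5-dien-2-yl]hexadeca-2,6,12-trienedioate
Conditions: 27, N-iodosuccinimide, CH2Cl2, −20 °C; then 26, −20 °C → rt
Reagents that add atoms: N-iodosuccinimide (IN1C(=O)CCC1=O)
Why: Wittig olefination with the alpha-iodo ylide made in the flask places the ester trans to the chain, as stabilised ylides do, and should give the (Z)-alpha-iodoenoate needed for C7=C8.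

Step 17
Reactants: 28 the diester
Product: 29 (4E,8R,10Z,14Z)-16-tert-butoxy-15-iodo-5,11-dimethyl-8-[(2E)-6-methylhepta-2,5-dien-2-yl]-16-oxohexadeca-4,10,14-trienoic acid
Conditions: LiOH, THF/H2O, 0 °C; then dilute HCl to pH 3
Reagents that add atoms: lithium hydroxide ([Li+].[OH-])
Why: Cold saponification should take the unhindered ethyl ester and leave the tert-butyl iodoenoate, which resists hydroxide.

Step 18
Reactants: 29 the acid
Product: 30 1-tert-butyl 16-(1,3-dioxoisoindolin-2-yl) (2Z,6Z,9R,12E)-2-iodo-6,12-dimethyl-9-[(2E)-6-methylhepta-2,5-dien-2-yl]hexadeca-2,6,12-trienedioate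
Conditions: N-hydroxyphthalimide, i-PrN=C=N-i-Pr, DMAP (cat.), CH2Cl2, rt
Reagents that add atoms: N-hydroxyphthalimide (ON1C(=O)c2ccccc2C1=O)
Why: Carbodiimide (Steglich-type) esterification gives the redox-active N-acyloxyphthalimide.

Step 19
Reactants: 30 the redox-active ester
Product: 31 tert-butyl (1E,5Z,8R,11E)-5,11-dimethyl-8-[(2E)-6-methylhepta-2,5-dien-2-yl]cyclotetradeca-1,5,11-triene-1-carboxylate
Conditions: NiCl2·6H2O (20 mol %), 2,2'-bipyridine (30 mol %), AgNO3 (30 mol %), LiCl, NMP, undivided cell, magnesium anode, reticulated vitreous carbon cathode, constant current, rt, 30 added by syringe pump (final concentration about 2 mM)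
Reagents that add atoms: none
Why: Proposed new method: zerovalent nickel–bipyridine formed at the cathode should insert into the C8–I bond, while single-electron reduction of the N-acyloxyphthalimide releases CO2 and phthalimide anion and leaves a primary radical at C9; capture of this radical by the alkenylnickel of the same molecule and reductive elimination from trivalent nickel form the C8–C9 bond. The closest known reaction type is the intermolecular nickel-electrocatalytic decarboxylative alkenylation of redox-active esters of 4-enoic acids with alkenyl iodides that joins polyene terpene chains; the intramolecular mode and the ester-bearing alkenyl iodide are the untested elements. The 14-membered ring closes end to end through a 15-membered nickelacycle (radical capture at nickel, then C(sp2)–C(sp3) reductive elimination), not by exo or endo radical addition to an alkene. No stereocentre is formed and C1 is not involved; the C7=C8 geometry is that of the (Z)-iodide, carried over with retention (the product descriptor becomes E only because carbon replaces iodine). The step needs ring closure to outrun chain growth, premature reduction and radical rearrangement: slow addition keeps the substrate dilute, the iodoenoate is the only site for nickel insertion and the phthalimide ester the only radical source, and the C9 radical has no 5-exo or 6-exo alkene within reach, its only internal partner (C11=C12) offering a reversible 3-exo closure.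

Step 20
Reactants: 31 the macrocyclic tert-butyl ester
Product: 33 (1E,5Z,8R,11E)-5,11-dimethyl-8-[(2E)-6-methylhepta-2,5-dien-2-yl]cyclotetradeca-1,5,11-triene-1-carboxylic acid, via silyl ester 32 (not isolated)
Conditions: Me3SiOTf, 2,6-lutidine, CH2Cl2, 0 °C; then pH 4 aqueous buffer
Reagents that add atoms: none
Why: Silyl-triflate-mediated cleavage of the tert-butyl ester (loss of isobutene, then hydrolysis of the silyl ester on work-up) avoids the protic acid that could protonate the trisubstituted alkenes.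

Compound list
1 | neryl acetate, (2Z)-3,7-dimethylocta-2,6-dien-1-yl acetate | CC(C)=CCC/C(C)=C\COC(C)=O | starting material
2 | ozonide of 1 at the 6,7-alkene, (2Z)-5-(5,5-dimethyl-1,2,4-trioxolan-3-yl)-3-methylpent-2-en-1-yl acetate | CC(=O)OC/C=C(/C)CCC1OOC(C)(C)O1 | intermediate
3 | (2Z)-6-hydroxy-3-methylhex-2-en-1-yl acetate | CC(=O)OC/C=C(/C)CCCO | intermediate
4 | (2Z)-6-[(tert-butyldimethylsilyl)oxy]-3-methylhex-2-en-1-yl acetate | CC(=O)OC/C=C(/C)CCCO[Si](C)(C)C(C)(C)C | intermediate
5 | (2Z)-6-[(tert-butyldimethylsilyl)oxy]-3-methylhex-2-en-1-ol | OC/C=C(/C)CCCO[Si](C)(C)C(C)(C)C | intermediate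
6 | {[(4Z)-6-bromo-4-methylhex-4-en-1-yl]oxy}(tert-butyl)dimethylsilane | BrC/C=C(/C)CCCO[Si](C)(C)C(C)(C)C | intermediate
7 | hex-5-ynoic acid | C#CCCCC(=O)O | starting material
8 | triisopropylsilyl 6-(triisopropylsilyl)hex-5-ynoate | CC(C)[Si](C#CCCCC(=O)O[Si](C(C)C)(C(C)C)C(C)C)(C(C)C)C(C)C | intermediate
9 | 6-(triisopropylsilyl)hex-5-ynoic acid | CC(C)[Si](C#CCCCC(=O)O)(C(C)C)C(C)C | intermediate
10 | (4S)-4-benzyl-1,3-oxazolidin-2-one | O=C1N[C@@H](Cc2ccccc2)CO1 | starting material
11 | 6-(triisopropylsilyl)hex-5-ynoic pivalic anhydride | CC(C)[Si](C#CCCCC(=O)OC(=O)C(C)(C)C)(C(C)C)C(C)C | intermediate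
12 | (4S)-4-benzyl-3-[6-(triisopropylsilyl)hex-5-ynoyl]-1,3-oxazolidin-2-one | CC(C)[Si](C#CCCCC(=O)N1[C@@H](Cc2ccccc2)COC1=O)(C(C)C)C(C)C | intermediate
13 | sodium (Z)-1-[(4S)-4-benzyl-2-oxo-1,3-oxazolidin-3-yl]-6-(triisopropylsilyl)hex-1-en-5-yn-1-olate | [Na+].[O-]/C(=C\CCC#C[Si](C(C)C)(C(C)C)C(C)C)N1[C@@H](Cc2ccccc2)COC1=O | intermediate
14 | (4S)-4-benzyl-3-[(2R)-2-{(2Z)-6-[(tert-butyldimethylsilyl)oxy]-3-methylhex-2-en-1-yl}-6-(triisopropylsilyl)hex-5-ynoyl]-1,3-oxazolidin-2-one | O=C(N1[C@@H](Cc2ccccc2)COC1=O)[C@@H](C/C=C(/C)CCCO[Si](C)(C)C(C)(C)C)CCC#C[Si](C(C)C)(C(C)C)C(C)C | intermediate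
15 | (2R)-2-{(2Z)-6-[(tert-butyldimethylsilyl)oxy]-3-methylhex-2-en-1-yl}-6-(triisopropylsilyl)hex-5-yn-1-ol | OC[C@@H](C/C=C(/C)CCCO[Si](C)(C)C(C)(C)C)CCC#C[Si](C(C)C)(C(C)C)C(C)C | intermediate
16 | (2R)-2-{(2Z)-6-[(tert-butyldimethylsilyl)oxy]-3-methylhex-2-en-1-yl}-6-(triisopropylsilyl)hex-5-ynal | O=C[C@@H](C/C=C(/C)CCCO[Si](C)(C)C(C)(C)C)CCC#C[Si](C(C)C)(C(C)C)C(C)C | intermediate
17 | (3R)-3-{(2Z)-6-[(tert-butyldimethylsilyl)oxy]-3-methylhex-2-en-1-yl}-7-(triisopropylsilyl)hepta-1,6-diyne | C#C[C@@H](C/C=C(/C)CCCO[Si](C)(C)C(C)(C)C)CCC#C[Si](C(C)C)(C(C)C)C(C)C | intermediate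
18 | prenyl chloride, 1-chloro-3-methylbut-2-ene | CC(C)=CCCl | starting material
19 | (E)-alkenyl(dimethyl)alane from 17 (methyl on the internal alkyne carbon, AlMe2 on the terminal carbon, cis to the methyl) | C[Al](C)/C=C(\C)[C@@H](C/C=C(/C)CCCO[Si](C)(C)C(C)(C)C)CCC#C[Si](C(C)C)(C(C)C)C(C)C | intermediate
20 | tert-butyldimethyl{[(4Z,7R,8E)-4,8,12-trimethyl-7-[4-(triisopropylsilyl)but-3-yn-1-yl]trideca-4,8,11-trien-1-yl]oxy}silane | CC(C)=CC/C=C(\C)[C@@H](C/C=C(/C)CCCO[Si](C)(C)C(C)(C)C)CCC#C[Si](C(C)C)(C(C)C)C(C)C | intermediate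
21 | (4Z,7R,8E)-7-(but-3-yn-1-yl)-4,8,12-trimethyltrideca-4,8,11-trien-1-ol | CC(C)=CC/C=C(\C)[C@@H](C/C=C(/C)CCCO)CCC#C | intermediate
22 | (E)-alkenyl(dimethyl)alane from 21, with the hydroxyl as its dimethylaluminium alkoxide | CC(C)=CC/C=C(\C)[C@@H](C/C=C(/C)CCCO[Al](C)C)CC/C(C)=C/[Al](C)C | intermediate
23 | (4Z,7R,8E)-7-[(3E)-4-iodo-3-methylbut-3-en-1-yl]-4,8,12-trimethyltrideca-4,8,11-trien-1-ol | CC(C)=CC/C=C(\C)[C@@H](C/C=C(/C)CCCO)CC/C(C)=C/I | intermediate
24 | (3-ethoxy-3-oxopropyl)zinc bromide | CCOC(=O)CC[Zn]Br | starting material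
25 | ethyl (4E,8R,10Z)-14-hydroxy-5,11-dimethyl-8-[(2E)-6-methylhepta-2,5-dien-2-yl]tetradeca-4,10-dienoate | CC(C)=CC/C=C(\C)[C@@H](C/C=C(/C)CCCO)CC/C(C)=C/CCC(=O)OCC | intermediate
26 | ethyl (4E,8R,10Z)-5,11-dimethyl-8-[(2E)-6-methylhepta-2,5-dien-2-yl]-14-oxotetradeca-4,10-dienoate | CC(C)=CC/C=C(\C)[C@@H](C/C=C(/C)CCC=O)CC/C(C)=C/CCC(=O)OCC | intermediate
27 | tert-butyl (triphenyl-λ5-phosphanylidene)acetate | CC(C)(C)OC(=O)C=P(c1ccccc1)(c1ccccc1)c1ccccc1 | starting material
28 | 1-tert-butyl 16-ethyl (2Z,6Z,9R,12E)-2-iodo-6,12-dimethyl-9-[(2E)-6-methylhepta-2,5-dien-2-yl]hexadeca-2,6,12-trienedioate | CC(C)=CC/C=C(\C)[C@@H](C/C=C(/C)CC/C=C(\I)C(=O)OC(C)(C)C)CC/C(C)=C/CCC(=O)OCC | intermediate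
29 | (4E,8R,10Z,14Z)-16-tert-butoxy-15-iodo-5,11-dimethyl-8-[(2E)-6-methylhepta-2,5-dien-2-yl]-16-oxohexadeca-4,10,14-trienoic acid | CC(C)=CC/C=C(\C)[C@@H](C/C=C(/C)CC/C=C(\I)C(=O)OC(C)(C)C)CC/C(C)=C/CCC(=O)O | intermediate
30 | 1-tert-butyl 16-(1,3-dioxoisoindolin-2-yl) (2Z,6Z,9R,12E)-2-iodo-6,12-dimethyl-9-[(2E)-6-methylhepta-2,5-dien-2-yl]hexadeca-2,6,12-trienedioate | CC(C)=CC/C=C(\C)[C@@H](C/C=C(/C)CC/C=C(\I)C(=O)OC(C)(C)C)CC/C(C)=C/CCC(=O)ON1C(=O)c2ccccc2C1=O | intermediate
31 | tert-butyl (1E,5Z,8R,11E)-5,11-dimethyl-8-[(2E)-6-methylhepta-2,5-dien-2-yl]cyclotetradeca-1,5,11-triene-1-carboxylate | CC(C)=CC/C=C(\C)[C@H]1C/C=C(/C)CC/C=C(/C(=O)OC(C)(C)C)CC/C=C(\C)CC1 | intermediate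
32 | trimethylsilyl (1E,5Z,8R,11E)-5,11-dimethyl-8-[(2E)-6-methylhepta-2,5-dien-2-yl]cyclotetradeca-1,5,11-triene-1-carboxylate | CC(C)=CC/C=C(\C)[C@H]1C/C=C(/C)CC/C=C(/C(=O)O[Si](C)(C)C)CC/C=C(\C)CC1 | intermediate
33 | (1E,5Z,8R,11E)-5,11-dimethyl-8-[(2E)-6-methylhepta-2,5-dien-2-yl]cyclotetradeca-1,5,11-triene-1-carboxylic acid | CC(C)=CC/C=C(\C)[C@H]1C/C=C(/C)CC/C=C(/C(=O)O)CC/C=C(\C)CC1 | target

Total step count: 20.
Longest linear sequence: 18 steps (steps 1–4, then 7–20).

Steps most likely to fail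

Step 19 (bears the label "Proposed new method:"). What may go wrong: radical capture between molecules, so that chains grow instead of the ring closing; cathodic loss of iodine from the electron-poor iodoenoate, or reduction of the C9 radical before it reaches nickel; erosion of the C11=C12 geometry through reversible 3-exo closure of the homoallylic radical. The fallback closes the same C8–C9 bond by a two-electron reaction of a known type, the intramolecular B-alkyl Suzuki–Miyaura coupling, and sets out from 23. Suzuki–Miyaura vinylation of the alkenyl iodide (vinylboronic acid pinacol ester, PdCl2(dppf), K3PO4, THF/H2O) should give the terminal diene (4Z,7R,8E)-4,8,12-trimethyl-7-[(3E)-3-methylhexa-3,5-dien-1-yl]trideca-4,8,11-trien-1-ol F1. Dess–Martin oxidation should give (4Z,7R,8E)-4,8,12-trimethyl-7-[(3E)-3-methylhexa-3,5-dien-1-yl]trideca-4,8,11-trienal F2, and the iodo-Wittig of step 16 (27, N-iodosuccinimide) should give tert-butyl (2Z,6Z,9R,10E)-2-iodo-6,10,14-trimethyl-9-[(3E)-3-methylhexa-3,5-dien-1-yl]pentadeca-2,6,10,13-tetraenoate F3. 9-Borabicyclo[3.3.1]nonane (THF, 0 °C → rt) should add only to the terminal CH2=CH of the diene, with boron on C9, to give the B-alkyl-9-borabicyclo[3.3.1]nonane F4, which is not isolated. PdCl2(dppf), AsPh3 and Cs2CO3 in DMF/THF/H2O at high dilution should then couple C9 with the iodoenoate carbon C8 with retention of alkene geometry, and the route is rejoined at 31.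

Step 11. What may go wrong: attack of the alkenylalane at the substituted terminus of the allyl–palladium intermediate (branched coupling), transfer of methyl instead of alkenyl, or homocoupling during the one-pot allylation. The fallback reverses the polarity of the coupling and sets out from 17. The carboalumination is run as before, but the alkenylalane 19 is quenched with iodine (THF, −30 °C) to give the (E)-alkenyl iodide tert-butyl{[(4Z,7R,8E)-9-iodo-4,8-dimethyl-7-[4-(triisopropylsilyl)but-3-yn-1-yl]nona-4,8-dien-1-yl]oxy}dimethylsilane F5. Stille coupling of this iodide with tributyl(3-methylbut-2-en-1-yl)stannane (Pd2(dba)3, AsPh3, DMF, rt) should deliver the prenyl group at its unsubstituted carbon, and the route is rejoined at 20.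

Step 20. What may go wrong: Lewis-acid-induced cyclisation or double-bond migration in the polyene, or incomplete cleavage of the hindered conjugated ester. The fallback replaces ester cleavage by a reduction–oxidation sequence and sets out from 31. Reduction with i-Bu2AlH (CH2Cl2, −78 → 0 °C) should give the allylic alcohol [(1E,5Z,8R,11E)-5,11-dimethyl-8-[(2E)-6-methylhepta-2,5-dien-2-yl]cyclotetradeca-1,5,11-trien-1-yl]methanol F6. Oxidation with MnO2 (CH2Cl2, rt) should give (1E,5Z,8R,11E)-5,11-dimethyl-8-[(2E)-6-methylhepta-2,5-dien-2-yl]cyclotetradeca-1,5,11-triene-1-carbaldehyde F7. Pinnick oxidation (NaClO2, NaH2PO4, 2-methylbut-2-ene, t-BuOH/H2O) then rejoins the route at 33.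

Further compounds
F1 | step 19 | (4Z,7R,8E)-4,8,12-trimethyl-7-[(3E)-3-methylhexa-3,5-dien-1-yl]trideca-4,8,11-trien-1-ol | CC(C)=CC/C=C(\C)[C@@H](C/C=C(/C)CCCO)CC/C(C)=C/C=C
F2 | step 19 | (4Z,7R,8E)-4,8,12-trimethyl-7-[(3E)-3-methylhexa-3,5-dien-1-yl]trideca-4,8,11-trienal | CC(C)=CC/C=C(\C)[C@@H](C/C=C(/C)CCC=O)CC/C(C)=C/C=C
F3 | step 19 | tert-butyl (2Z,6Z,9R,10E)-2-iodo-6,10,14-trimethyl-9-[(3E)-3-methylhexa-3,5-dien-1-yl]pentadeca-2,6,10,13-tetraenoate | CC(C)=CC/C=C(\C)[C@@H](C/C=C(/C)CC/C=C(\I)C(=O)OC(C)(C)C)CC/C(C)=C/C=C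
F4 | step 19 | B-alkyl-9-borabicyclo[3.3.1]nonane from F3 (boron on C9) | CC(C)=CC/C=C(\C)[C@@H](C/C=C(/C)CC/C=C(\I)C(=O)OC(C)(C)C)CC/C(C)=C/CCB1C2CCCC1CCC2
F5 | step 11 | tert-butyl{[(4Z,7R,8E)-9-iodo-4,8-dimethyl-7-[4-(triisopropylsilyl)but-3-yn-1-yl]nona-4,8-dien-1-yl]oxy}dimethylsilane | I/C=C(\C)[C@@H](C/C=C(/C)CCCO[Si](C)(C)C(C)(C)C)CCC#C[Si](C(C)C)(C(C)C)C(C)C
F6 | step 20 | [(1E,5Z,8R,11E)-5,11-dimethyl-8-[(2E)-6-methylhepta-2,5-dien-2-yl]cyclotetradeca-1,5,11-trien-1-yl]methanol | CC(C)=CC/C=C(\C)[C@H]1C/C=C(/C)CC/C=C(/CO)CC/C=C(\C)CC1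
F7 | step 20 | (1E,5Z,8R,11E)-5,11-dimethyl-8-[(2E)-6-methylhepta-2,5-dien-2-yl]cyclotetradeca-1,5,11-triene-1-carbaldehyde | CC(C)=CC/C=C(\C)[C@H]1C/C=C(/C)CC/C=C(/C=O)CC/C=C(\C)CC1
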